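**Retrosynthetic overview**

- The target is ring A (C1 carbinol with CH2OAc, C3 chain, C5 ring B; the three carbon substituents cis) carrying ring B, a cis-4,5-disubstituted cyclopent-2-enone (C1' on C5, C2'=O, C3'=C4', C5'–CH3).
- The strategy rests on this feature: C1'–C5' is the C=C of a (Z)-prop-1-enyl group on C5, C3'/C4' are ethyne and C2' is CO. A sulfur on the CH2 of C1, cis to the propenyl group and bishomoallylic to its C=C, directs a three-component [2+2+1] annulation and is later exchanged for OAc through a spiro-epoxide.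
- Disconnections: hydroperoxide by Schenck ene reaction of the skipped diene; CH2OAc from CH2SPh; ring B by Pauson–Khand reaction; chain by alkyne carboalumination/prenylation; Z-propenyl by lactol Wittig reaction; ring A by ozonolysis of a Diels–Alder norbornene.
- Ring order: ring A first (made inside the norbornene in step 1, released in step 4), ring B last (step 10).

Key step: step 10

Assumption: the oxazaborolidinone from N-tosyl-(R)-tryptophan is taken to give the (1S,2S,4S) adduct 3, the mirror image of the adduct associated with the (S)-tryptophan catalyst; if the sense is the reverse, the other catalyst enantiomer is used.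

**Route**

Step 1
Reactants: 1 cyclopenta-1,3-diene; 2 2-bromoprop-2-enal
Product: 3 (1S,2S,4S)-2-bromobicyclo[2.2.1]hept-5-ene-2-carbaldehyde (CHO exo, Br endo)
Conditions: oxazaborolidinone from N-tosyl-(R)-tryptophan and BuB(OH)2 (10 mol%), CH2Cl2, −78 °C
Reagents that add atoms: none
Why: Catalytic enantioselective Diels–Alder reaction of an α-bromo enal, in which the exo-formyl transition state and the catalyst-shielded enal face set C1, C2 and C4 of the norbornene (later C5, C1 and C3 of ring A) together.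

Step 2
Reactants: 3 (1S,2S,4S)-2-bromobicyclo[2.2.1]hept-5-ene-2-carbaldehyde
Product: 4 [(1S,2S,4S)-2-bromobicyclo[2.2.1]hept-5-en-2-yl]methanol (CH2OH exo, Br endo)
Conditions: NaBH4, MeOH–THF, −20 → 0 °C
Reagents that add atoms: none
Why: Chemoselective borohydride reduction of the aldehyde, which leaves the tertiary bromide and all stereocentres untouched.

Step 3
Reactants: 4 [(1S,2S,4S)-2-bromobicyclo[2.2.1]hept-5-en-2-yl]methanol
Product: 6 (1S,2R,4S)-2-(hydroxymethyl)bicyclo[2.2.1]hept-5-en-2-ol (OH exo, CH2OH endo), via exo-oxygen spiro-epoxide 5 (not isolated)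
Conditions: KOH, DMSO–H2O, 20 °C then 90 °C
Reagents that add atoms: water (delivered as hydroxide from KOH), O
Why: Intramolecular Williamson displacement of the endo bromide by the exo CH2O− inverts C2 (oxygen exo, CH2 endo), and SN2 opening of the spiro-epoxide by hydroxide at its primary carbon leaves C2 untouched, giving the exo tertiary alcohol with an endo CH2OH.

Step 4
Reactants: 6 (1S,2R,4S)-2-(hydroxymethyl)bicyclo[2.2.1]hept-5-en-2-ol
Product: 7 (3aR,5S,6aR)-1,3a-dihydroxyhexahydro-1H-cyclopenta[c]furan-5-carbaldehyde (lactol, both anomers)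
Conditions: O3, CH2Cl2–MeOH, −78 °C; then Me2S, −78 → 20 °C
Reagents that add atoms: ozone, [O-][O+]=O
Why: Ozonolysis of the strained alkene releases ring A as a cis-1,3-dialdehyde, and the formyl group on C5, which is cis to the endo CH2OH, closes to a five-membered lactol, so the two aldehydes are differentiated without changing any ring stereocentre.

Step 5
Reactants: 7 (3aR,5S,6aR)-1,3a-dihydroxyhexahydro-1H-cyclopenta[c]furan-5-carbaldehyde
Product: 8 (3aR,5S,6aR)-5-ethynylhexahydro-1H-cyclopenta[c]furan-1,3a-diol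
Conditions: dimethyl (1-diazo-2-oxopropyl)phosphonate (1.1 equiv), K2CO3, MeOH, 0 → 20 °C
Reagents that add atoms: dimethyl (1-diazo-2-oxopropyl)phosphonate, COP(=O)(OC)C(=[N+]=[N-])C(C)=O
Why: Ohira–Bestmann homologation converts the free aldehyde on C3 into the ethynyl group, while the lactol-masked aldehyde should react far more slowly and the mild carbonate base should leave the α-stereocentre (cis-1,3, not strained) in place.

Step 6
Reactants: 8 (3aR,5S,6aR)-5-ethynylhexahydro-1H-cyclopenta[c]furan-1,3a-diol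
Product: 9 (1R,2S,4S)-4-ethynyl-1-(hydroxymethyl)-2-[(1Z)-prop-1-en-1-yl]cyclopentan-1-ol
Conditions: EtPPh3Br, KN(SiMe3)2 (excess), THF, −78 → 0 °C
Reagents that add atoms: ethyltriphenylphosphonium bromide, CC[P+](c1ccccc1)(c1ccccc1)c1ccccc1.[Br-]
Why: Salt-free Wittig reaction of a non-stabilised ylide with the open hydroxy-aldehyde form of the lactol gives the Z alkene under kinetic control and frees the primary alcohol.

Step 7
Reactants: 9 (1R,2S,4S)-4-ethynyl-1-(hydroxymethyl)-2-[(1Z)-prop-1-en-1-yl]cyclopentan-1-ol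
Product: 10 [(1R,2S,4S)-4-ethynyl-1-hydroxy-2-[(1Z)-prop-1-en-1-yl]cyclopentyl]methyl 4-methylbenzenesulfonate
Conditions: TsCl, Et3N, DMAP (cat.), CH2Cl2, 0 °C
Reagents that add atoms: 4-methylbenzenesulfonyl chloride, Cc1ccc(cc1)S(=O)(=O)Cl
Why: Sulfonylation selects the primary hydroxyl over the tertiary one on steric grounds.

Step 8
Reactants: 10 [(1R,2S,4S)-4-ethynyl-1-hydroxy-2-[(1Z)-prop-1-en-1-yl]cyclopentyl]methyl 4-methylbenzenesulfonate; 11 benzenethiol
Product: 13 (1R,2S,4S)-4-ethynyl-1-[(phenylsulfanyl)methyl]-2-[(1Z)-prop-1-en-1-yl]cyclopentan-1-ol, via spiro-epoxide 12 (not isolated)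
Conditions: K2CO3, MeOH (degassed), 50 °C
Reagents that add atoms: none
Why: Base closes the hydroxy tosylate to the spiro-epoxide (Williamson reaction at CH2) and thiophenoxide opens it by SN2 at the same primary carbon, so C1 keeps its configuration and the sulfur ends cis to the propenyl group.

Step 9
Reactants: 13 (1R,2S,4S)-4-ethynyl-1-[(phenylsulfanyl)methyl]-2-[(1Z)-prop-1-en-1-yl]cyclopentan-1-ol; 14 1-bromo-3-methylbut-2-ene
Product: 16 (1R,2S,4S)-4-[(2E)-6-methylhepta-2,5-dien-2-yl]-1-[(phenylsulfanyl)methyl]-2-[(1Z)-prop-1-en-1-yl]cyclopentan-1-ol, via alkenylalane 15 (not isolated)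
Conditions: AlMe3 (3.5 equiv), Cp2ZrCl2 (25 mol%), CH2Cl2, 0 → 23 °C; then 14, Pd(PPh3)4 (5 mol%), THF, 23 °C; aqueous work-up
Reagents that add atoms: trimethylaluminium, C[Al](C)C
Why: Negishi zirconium-catalysed syn carboalumination places methyl on the internal and aluminium on the terminal alkyne carbon, and palladium-catalysed allylation of the alkenylalane at the primary carbon of prenyl bromide proceeds with retention, which fixes the 2E geometry of the skipped diene.

Step 10
Reactants: 16 (1R,2S,4S)-4-[(2E)-6-methylhepta-2,5-dien-2-yl]-1-[(phenylsulfanyl)methyl]-2-[(1Z)-prop-1-en-1-yl]cyclopentan-1-ol; 17 ethyne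
Product: 18 (4R,5S)-5-{(1S,2R,4S)-2-hydroxy-4-[(2E)-6-methylhepta-2,5-dien-2-yl]-2-[(phenylsulfanyl)methyl]cyclopentyl}-4-methylcyclopent-2-en-1-one
Conditions: Co2(CO)8 (1.5 equiv), ethyne (1 atm), CH2Cl2, 23 °C, then N2 purge; 16, NMO (6 equiv), 0 → 23 °C; NH4Cl (aq.), air
Reagents that add atoms: carbon monoxide (delivered by Co2(CO)8), [C-]#[O+]
Why: Proposed new method: the amine N-oxide removes one CO from the ethyne–Co2(CO)6 complex, the thioether on the CH2 of C1 takes the vacant site and delivers cobalt to the Z C=C on C5, the alkene inserts into a Co–C(ethyne) bond so that C4'–C5' forms and cobalt sits on C1' in a six-membered S,C-chelate, CO inserts into Co–C1' (C1'–C2') and reductive elimination forms C2'–C3'; the closest known reaction type is the sulfide- or amine-directed intermolecular Pauson–Khand reaction of terminal homoallylic and bishomoallylic alkenes with alkyne–Co2(CO)6 complexes, here asked to accept an acyclic Z-1,2-disubstituted alkene. Ring B closes as a three-component [2+2+1] cycloaddition, its last bond by reductive elimination from the acyl cobaltacycle. C1' and C5' are set together: syn addition across the Z alkene places ring A and the C5' methyl cis, and the face is fixed because A(1,3) strain with the Z methyl holds C5–H in the alkene plane, so the sulfur-bound cobalt reaches only the face on the C1 side, which models as (1'S,5'R). The step needs chemoselectivity for the propenyl group over the two trisubstituted chain alkenes and the regiochemistry with C1' next to C=O; both follow from chelation, since only the propenyl C=C is within reach of sulfur and the chelate puts cobalt on the tether-side carbon. The cis arrangement is kinetic and base-labile, so the later steps avoid enolising conditions.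

Step 11
Reactants: 18 (4R,5S)-5-{(1S,2R,4S)-2-hydroxy-4-[(2E)-6-methylhepta-2,5-dien-2-yl]-2-[(phenylsulfanyl)methyl]cyclopentyl}-4-methylcyclopent-2-en-1-one
Product: 20 (4R,5S)-4-methyl-5-{(3R,4S,6S)-6-[(2E)-6-methylhepta-2,5-dien-2-yl]-1-oxaspiro[2.4]heptan-4-yl}cyclopent-2-en-1-one, via sulfonium triflate 19 (not isolated)
Conditions: MeOTf, 2,6-di-tert-butyl-4-methylpyridine, CH2Cl2, 0 → 23 °C; then K2CO3 (aq.), 0 °C
Reagents that add atoms: none
Why: S-Methylation turns the sulfide into a methyl(phenyl)sulfonium leaving group and the tertiary alkoxide displaces it at CH2 (3-exo-tet epoxide closure of a β-hydroxy sulfonium salt), so C1 keeps its configuration while the brief cold carbonate treatment is meant to spare the C1' hydrogen.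

Step 12
Reactants: 20 (4R,5S)-4-methyl-5-{(3R,4S,6S)-6-[(2E)-6-methylhepta-2,5-dien-2-yl]-1-oxaspiro[2.4]heptan-4-yl}cyclopent-2-en-1-one
Product: 21 [(1R,2S,4S)-1-hydroxy-4-[(2E)-6-methylhepta-2,5-dien-2-yl]-2-[(1S,5R)-5-methyl-2-oxocyclopent-3-en-1-yl]cyclopentyl]methyl acetate
Conditions: CsOAc, AcOH, DMF, 50 °C
Reagents that add atoms: cesium acetate, CC(=O)[O-].[Cs+]
Why: Buffered SN2 opening of the 2,2-disubstituted epoxide by acetate at the primary carbon leaves C1 untouched, and the acetate/acetic acid buffer is too weakly basic to enolise the cis enone.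

Step 13
Reactants: 21 [(1R,2S,4S)-1-hydroxy-4-[(2E)-6-methylhepta-2,5-dien-2-yl]-2-[(1S,5R)-5-methyl-2-oxocyclopent-3-en-1-yl]cyclopentyl]methyl acetate
Product: 22 [(1R,2S,4S)-4-[(2E,4E)-6-hydroperoxy-6-methylhepta-2,4-dien-2-yl]-1-hydroxy-2-[(1S,5R)-5-methyl-2-oxocyclopent-3-en-1-yl]cyclopentyl]methyl acetate (target)
Conditions: O2, tetraphenylporphyrin (cat.), visible light, CH2Cl2, −20 °C, stopped at partial conversion
Reagents that add atoms: dioxygen, O=O
Why: Schenck ene reaction of singlet oxygen at the terminal trisubstituted alkene with abstraction of a doubly allylic C4 hydrogen on the more crowded side gives the tertiary C6 hydroperoxide and a new 4E alkene conjugated with the 2E alkene; the enone is inert and no stereocentre is formed.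

**Compound list**

1 | cyclopenta-1,3-diene (freshly cracked from its dimer) | C1=CC=CC1 | starting material
2 | 2-bromoprop-2-enal | C=C(Br)C=O | starting material
3 | (1S,2S,4S)-2-bromobicyclo[2.2.1]hept-5-ene-2-carbaldehyde (CHO exo, Br endo) | C1=C[C@@H]2C[C@H]1C[C@]2(C=O)Br | intermediate
4 | [(1S,2S,4S)-2-bromobicyclo[2.2.1]hept-5-en-2-yl]methanol | C1=C[C@@H]2C[C@H]1C[C@]2(CO)Br | intermediate
5 | (1S,2R,4S)-spiro[bicyclo[2.2.1]hept-5-ene-2,2'-oxirane] (O exo, CH2 endo) | C1=C[C@@H]2C[C@H]1C[C@]2(O3)C3 | intermediate (not isolated)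
6 | (1S,2R,4S)-2-(hydroxymethyl)bicyclo[2.2.1]hept-5-en-2-ol | C1=C[C@@H]2C[C@H]1C[C@]2(O)CO | intermediate
7 | (3aR,5S,6aR)-1,3a-dihydroxyhexahydro-1H-cyclopenta[c]furan-5-carbaldehyde (both anomers) | OC3[C@@H]1C[C@H](C=O)C[C@]1(O)CO3 | intermediate
8 | (3aR,5S,6aR)-5-ethynylhexahydro-1H-cyclopenta[c]furan-1,3a-diol (both anomers) | OC3[C@@H]1C[C@H](C#C)C[C@]1(O)CO3 | intermediate
9 | (1R,2S,4S)-4-ethynyl-1-(hydroxymethyl)-2-[(1Z)-prop-1-en-1-yl]cyclopentan-1-ol | C/C=C\[C@@H]1C[C@H](C#C)C[C@]1(O)CO | intermediate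
10 | [(1R,2S,4S)-4-ethynyl-1-hydroxy-2-[(1Z)-prop-1-en-1-yl]cyclopentyl]methyl 4-methylbenzenesulfonate | C/C=C\[C@@H]1C[C@H](C#C)C[C@]1(O)COS(=O)(=O)c1ccc(C)cc1 | intermediate
11 | benzenethiol | Sc1ccccc1 | starting material
12 | (3R,4S,6S)-6-ethynyl-4-[(1Z)-prop-1-en-1-yl]-1-oxaspiro[2.4]heptane | C/C=C\[C@@H]1C[C@H](C#C)C[C@]1(O2)C2 | intermediate (not isolated)
13 | (1R,2S,4S)-4-ethynyl-1-[(phenylsulfanyl)methyl]-2-[(1Z)-prop-1-en-1-yl]cyclopentan-1-ol | C/C=C\[C@@H]1C[C@H](C#C)C[C@]1(O)CSc1ccccc1 | intermediate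
14 | 1-bromo-3-methylbut-2-ene | CC(C)=CCBr | starting material
15 | (E)-alkenyl(dimethyl)alane of 13, with the tertiary oxygen as its dimethylaluminium alkoxide | C/C=C\[C@@H]1C[C@H](/C(C)=C/[Al](C)C)C[C@]1(O[Al](C)C)CSc1ccccc1 | intermediate (not isolated)
16 | (1R,2S,4S)-4-[(2E)-6-methylhepta-2,5-dien-2-yl]-1-[(phenylsulfanyl)methyl]-2-[(1Z)-prop-1-en-1-yl]cyclopentan-1-ol | C/C=C\[C@@H]1C[C@H](/C(C)=C/CC=C(C)C)C[C@]1(O)CSc1ccccc1 | intermediate
17 | ethyne | C#C | starting material
18 | (4R,5S)-5-{(1S,2R,4S)-2-hydroxy-4-[(2E)-6-methylhepta-2,5-dien-2-yl]-2-[(phenylsulfanyl)methyl]cyclopentyl}-4-methylcyclopent-2-en-1-one | c1ccccc1SC[C@@]1(O)C[C@@H](/C(C)=C/CC=C(C)C)C[C@H]1[C@H]1C(=O)C=C[C@H]1C | intermediate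
19 | S-methyl-S-phenylsulfonium trifluoromethanesulfonate of 18 (both configurations at sulfur) | C[S+](c1ccccc1)C[C@@]1(O)C[C@@H](/C(C)=C/CC=C(C)C)C[C@H]1[C@H]1C(=O)C=C[C@H]1C.[O-]S(=O)(=O)C(F)(F)F | intermediate (not isolated)
20 | (4R,5S)-4-methyl-5-{(3R,4S,6S)-6-[(2E)-6-methylhepta-2,5-dien-2-yl]-1-oxaspiro[2.4]heptan-4-yl}cyclopent-2-en-1-one | C1O[C@@]12C[C@@H](/C(C)=C/CC=C(C)C)C[C@H]2[C@H]2C(=O)C=C[C@H]2C | intermediate
21 | [(1R,2S,4S)-1-hydroxy-4-[(2E)-6-methylhepta-2,5-dien-2-yl]-2-[(1S,5R)-5-methyl-2-oxocyclopent-3-en-1-yl]cyclopentyl]methyl acetate | CC(=O)OC[C@@]1(O)C[C@@H](/C(C)=C/CC=C(C)C)C[C@H]1[C@H]1C(=O)C=C[C@H]1C | intermediate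
22 | [(1R,2S,4S)-4-[(2E,4E)-6-hydroperoxy-6-methylhepta-2,4-dien-2-yl]-1-hydroxy-2-[(1S,5R)-5-methyl-2-oxocyclopent-3-en-1-yl]cyclopentyl]methyl acetate | CC(=O)OC[C@@]1(O)C[C@@H](/C(C)=C/C=C/C(C)(C)OO)C[C@H]1[C@H]1C(=O)C=C[C@H]1C | target

**Step count**

Total steps: 13. Longest linear sequence: 13 steps (1 and 2 to 22).

**Steps most likely to fail**

1. Step 10. The internal Z alkene may fail to insert before the cobalt complex decomposes, or chelation by the aryl sulfide may be too weak to control conversion, face and regiochemistry.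
 Fallback with known reactions, setting out from 8 and coming back at 21. Ring B is built on an alkyne at C5 with ethene as the alkene partner, and the methyl group is added afterwards.
 - Lactol 8 is olefinated with chloromethylenetriphenylphosphorane (ClCH2PPh3Cl, KN(SiMe3)2) to the chloroalkene diol F1.
 - Carboalumination as in step 9 gives the alkenylalane F2, and palladium-catalysed coupling with 14 gives the prenylated chloroalkene F3.
 - LiN(i-Pr)2 in excess eliminates HCl to the ethynyl diol F4.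
 - Co2(CO)8 converts F4 into the dicobalt hexacarbonyl complex F5, which undergoes the Pauson–Khand reaction with ethene under pressure (Me3NO) to the 2-substituted cyclopent-2-enone F6.
 - Me2CuLi adds methyl at C5', and protonation of the enolate at −78 °C anti to the new methyl gives the cis ketone F7. The C5' configuration relative to ring A rests on substrate control only here, so the two cis diastereomers may have to be separated.
 - LiN(i-Pr)2 and Me3SiCl give the tris(trimethylsilyl) enol ether F8 on the CH2 side, and Saegusa–Ito oxidation with Pd(OAc)2 in MeCN, followed by mild acidic work-up, gives the enone diol F9.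
 - AcCl and 2,4,6-collidine at −78 °C acetylate the primary hydroxyl to give 21.

2. Step 13. Singlet oxygen may attack the C2=C3 alkene next to ring A, abstract a methyl hydrogen at the terminal alkene (secondary hydroperoxide), or react a second time.
 Fallback setting out from 13 and coming back at 22. The tertiary oxygen is brought in with the chain and converted into the hydroperoxide at the end.
 - The iodo alcohol F10 is made from 2-methylbut-3-yn-2-ol by hydrostannation (Bu3SnH, Pd(PPh3)4 cat.) and iodination.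
 - Alkenylalane 15, formed from 13 as in step 9, is coupled with F10 (Pd(PPh3)4) to the dienyl carbinol F11.
 - The conditions of step 10 give the cyclopentenone F12; those of step 11 give the sulfonium triflate F13 and then the spiro-epoxide F14; those of step 12 give the acetate F15.
 - Perhydrolysis of the tertiary dienylic alcohol of F15 (50% H2O2, TsOH cat., Et2O, 0 °C) gives 22. The hydroperoxide should enter at the less hindered gem-dimethyl end of the pentadienyl cation.

3. Step 11. The base used for epoxide closure may enolise C1' and erode the cis relation on ring B, or deprotonate the sulfonium salt to an ylide instead of closing the ring.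
 Fallback setting out from 18 and coming back at 21, in which no alkoxide is generated next to the enone.
 - NaIO4 (MeOH–H2O, 0 °C) oxidises the sulfide to the sulfoxide F16.
 - Pummerer rearrangement (trifluoroacetic anhydride, 2,6-lutidine, MeCN, 0 °C) gives the α-(trifluoroacetoxy) sulfide F17, which is hydrolysed with cold aqueous NaHCO3 to the α-hydroxy aldehyde F18.
 - NaBH(OAc)3 reduces the aldehyde in the presence of the enone to the enone diol F9.
 - Acetylation of the primary hydroxyl (AcCl, 2,4,6-collidine) gives 21.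

**Further compounds**

F1 | step 10 | (1R,2S,4S)-2-(2-chloroethenyl)-4-ethynyl-1-(hydroxymethyl)cyclopentan-1-ol (E/Z mixture) | ClC=C[C@@H]1C[C@H](C#C)C[C@]1(O)CO
F2 | step 10 | (E)-alkenyl(dimethyl)alane of F1 with both oxygens as dimethylaluminium alkoxides | ClC=C[C@@H]1C[C@H](/C(C)=C/[Al](C)C)C[C@]1(O[Al](C)C)CO[Al](C)C
F3 | step 10 | (1R,2S,4S)-2-(2-chloroethenyl)-1-(hydroxymethyl)-4-[(2E)-6-methylhepta-2,5-dien-2-yl]cyclopentan-1-ol | ClC=C[C@@H]1C[C@H](/C(C)=C/CC=C(C)C)C[C@]1(O)CO
F4 | step 10 | (1R,2S,4S)-2-ethynyl-1-(hydroxymethyl)-4-[(2E)-6-methylhepta-2,5-dien-2-yl]cyclopentan-1-ol | C#C[C@@H]1C[C@H](/C(C)=C/CC=C(C)C)C[C@]1(O)CO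
F5 | step 10 | dicobalt hexacarbonyl complex of the alkyne of F4 | O=C=[Co]12(=C=O)(=C=O)[CH]3[C]1([C@@H]4C[C@H](/C(C)=C/CC=C(C)C)C[C@]4(O)CO)[Co]23(=C=O)(=C=O)=C=O
F6 | step 10 | 2-{(1S,2R,4S)-2-hydroxy-2-(hydroxymethyl)-4-[(2E)-6-methylhepta-2,5-dien-2-yl]cyclopentyl}cyclopent-2-en-1-one | O=C1CCC=C1[C@@H]1C[C@H](/C(C)=C/CC=C(C)C)C[C@]1(O)CO
F7 | step 10 | (2S,3R)-2-{(1S,2R,4S)-2-hydroxy-2-(hydroxymethyl)-4-[(2E)-6-methylhepta-2,5-dien-2-yl]cyclopentyl}-3-methylcyclopentan-1-one | OC[C@@]1(O)C[C@@H](/C(C)=C/CC=C(C)C)C[C@H]1[C@H]1C(=O)CC[C@H]1C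
F8 | step 10 | trimethylsilyl enol ether of F7 towards C3', with both hydroxyls as trimethylsilyl ethers | C[Si](C)(C)OC[C@@]1(O[Si](C)(C)C)C[C@@H](/C(C)=C/CC=C(C)C)C[C@H]1[C@H]1C(O[Si](C)(C)C)=CC[C@H]1C
F9 | step 10 | (4R,5S)-5-{(1S,2R,4S)-2-hydroxy-2-(hydroxymethyl)-4-[(2E)-6-methylhepta-2,5-dien-2-yl]cyclopentyl}-4-methylcyclopent-2-en-1-one | OC[C@@]1(O)C[C@@H](/C(C)=C/CC=C(C)C)C[C@H]1[C@H]1C(=O)C=C[C@H]1C
F10 | step 13 | (3E)-4-iodo-2-methylbut-3-en-2-ol | CC(C)(O)/C=C/I
F11 | step 13 | (1R,2S,4S)-4-[(2E,4E)-6-hydroxy-6-methylhepta-2,4-dien-2-yl]-1-[(phenylsulfanyl)methyl]-2-[(1Z)-prop-1-en-1-yl]cyclopentan-1-ol | C/C=C\[C@@H]1C[C@H](/C(C)=C/C=C/C(C)(C)O)C[C@]1(O)CSc1ccccc1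
F12 | step 13 | (4R,5S)-5-{(1S,2R,4S)-2-hydroxy-4-[(2E,4E)-6-hydroxy-6-methylhepta-2,4-dien-2-yl]-2-[(phenylsulfanyl)methyl]cyclopentyl}-4-methylcyclopent-2-en-1-one | c1ccccc1SC[C@@]1(O)C[C@@H](/C(C)=C/C=C/C(C)(C)O)C[C@H]1[C@H]1C(=O)C=C[C@H]1C
F13 | step 13 | S-methyl-S-phenylsulfonium trifluoromethanesulfonate of F12 | C[S+](c1ccccc1)C[C@@]1(O)C[C@@H](/C(C)=C/C=C/C(C)(C)O)C[C@H]1[C@H]1C(=O)C=C[C@H]1C.[O-]S(=O)(=O)C(F)(F)F
F14 | step 13 | (4R,5S)-5-{(3R,4S,6S)-6-[(2E,4E)-6-hydroxy-6-methylhepta-2,4-dien-2-yl]-1-oxaspiro[2.4]heptan-4-yl}-4-methylcyclopent-2-en-1-one | C1O[C@@]12C[C@@H](/C(C)=C/C=C/C(C)(C)O)C[C@H]2[C@H]2C(=O)C=C[C@H]2C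
F15 | step 13 | [(1R,2S,4S)-1-hydroxy-4-[(2E,4E)-6-hydroxy-6-methylhepta-2,4-dien-2-yl]-2-[(1S,5R)-5-methyl-2-oxocyclopent-3-en-1-yl]cyclopentyl]methyl acetate | CC(=O)OC[C@@]1(O)C[C@@H](/C(C)=C/C=C/C(C)(C)O)C[C@H]1[C@H]1C(=O)C=C[C@H]1C
F16 | step 11 | (4R,5S)-5-{(1S,2R,4S)-2-hydroxy-4-[(2E)-6-methylhepta-2,5-dien-2-yl]-2-[(phenylsulfinyl)methyl]cyclopentyl}-4-methylcyclopent-2-en-1-one (both configurations at sulfur) | O=S(c1ccccc1)C[C@@]1(O)C[C@@H](/C(C)=C/CC=C(C)C)C[C@H]1[C@H]1C(=O)C=C[C@H]1C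
F17 | step 11 | α-(trifluoroacetoxy) sulfide from the Pummerer rearrangement of F16 (both configurations at the new carbon) | FC(F)(F)C(=O)OC(Sc1ccccc1)[C@@]1(O)C[C@@H](/C(C)=C/CC=C(C)C)C[C@H]1[C@H]1C(=O)C=C[C@H]1C
F18 | step 11 | (1R,2S,4S)-1-hydroxy-4-[(2E)-6-methylhepta-2,5-dien-2-yl]-2-[(1S,5R)-5-methyl-2-oxocyclopent-3-en-1-yl]cyclopentane-1-carbaldehyde | O=C[C@@]1(O)C[C@@H](/C(C)=C/CC=C(C)C)C[C@H]1[C@H]1C(=O)C=C[C@H]1C
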